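**Retrosynthetic overview**

1. Germacrane numbering: C1 ring ketone, C3 acetoxy carbinol, Z‑C4=C5, C6 lactone O–CH, C7=C11 butenolide alkene, C10=C14 exocyclic methylene, C12 lactone C=O, C13 CH2OAc.
2. Feature used: C6 is the γ‑carbon of the C7=C11 butenolide (five‑membered lactone) and is bonded to sp2 C5 of the Z‑C4=C5 alkene of the ten‑membered carbocycle. C5–C6 is therefore cut into a butenolide dienolate (used as its 2‑silyloxyfuran) and a Z‑vinyl iodide.
3. Seco precursor 18: C1–C2 by aldol addition of the enolate of (Z)‑4‑iodo‑3‑methylbut‑3‑en‑2‑one to a 2‑alkylacrolein; C3 by CBS reduction; O1 silylated, O3 acetylated.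
4. Butenolide ring first, by anti‑carbomagnesiation/carboxylation of but‑2‑yne‑1,4‑diol with pent‑4‑enylmagnesium bromide; the C1 aldehyde and C10 methylene follow by alkene cleavage and α‑methylenation.
5. Ring order: butenolide (step 1), then the ten‑membered carbocycle with C6 (step 11); afterwards desilylation, C13 acetylation and C1 oxidation.

Key step: step 11

Remark: C1 is carried as a mixture of epimers because it ends as the ketone, and but‑3‑yn‑2‑ol is used as the racemate because its carbinol centre is oxidised away in step 6.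

**Route**

Step 1
Reactants: 1 but‑2‑yne‑1,4‑diol; 2 5‑bromopent‑1‑ene
Product: 6 3‑(hydroxymethyl)‑4‑(pent‑4‑en‑1‑yl)furan‑2(5H)‑one, via pent‑4‑en‑1‑ylmagnesium bromide 3 (not isolated), via alkenylmagnesium chelate 4 (not isolated), via Z‑hydroxy acid 5 (not isolated)
Conditions: Mg, THF (2 to 3); 1 added to 3 (3.5 equiv), CuI (10 mol%), THF, 0 °C to 50 °C; CO2 (g), −20 °C to rt; 2 M HCl
Reagents that add atoms: carbon dioxide O=C=O
Why: Copper‑assisted anti‑carbomagnesiation of a propargylic alkoxide (Duboudin–Jousseaume type) puts the pentenyl group on one alkyne carbon and magnesium on the other, cis to the chelating CH2O, so that carboxylation and acidification should give a Z‑γ‑hydroxy acid that lactonises to the 3,4‑disubstituted butenolide; the free diol is used as its dialkoxide so that no β‑leaving group sits next to the alkenylmagnesium, and no stereocentre is formed.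

Step 2
Reactants: 6 3‑(hydroxymethyl)‑4‑(pent‑4‑en‑1‑yl)furan‑2(5H)‑one
Product: 7 3‑{[(tert‑butyldimethylsilyl)oxy]methyl}‑4‑(pent‑4‑en‑1‑yl)furan‑2(5H)‑one
Conditions: TBSCl, imidazole, CH2Cl2, 0 °C to rt
Reagents that add atoms: tert‑butyldimethylsilyl chloride CC(C)(C)[Si](C)(C)Cl
Why: Standard silyl ether formation on the primary allylic alcohol masks O13 for the basic and organometallic steps that follow.

Step 3
Reactants: 7 3‑{[(tert‑butyldimethylsilyl)oxy]methyl}‑4‑(pent‑4‑en‑1‑yl)furan‑2(5H)‑one
Product: 8 4‑[4‑{[(tert‑butyldimethylsilyl)oxy]methyl}‑5‑oxo‑2,5‑dihydrofuran‑3‑yl]butanal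
Conditions: OsO4 (2 mol%), NaIO4, 2,6‑lutidine, dioxane–H2O 3:1, rt
Reagents that add atoms: osmium tetroxide O=[Os](=O)(=O)=O (catalytic oxygen donor); sodium periodate [Na+].[O-]I(=O)(=O)=O (terminal oxidant)
Why: Lemieux–Johnson oxidative cleavage attacks only the electron‑rich monosubstituted alkene, since the tetrasubstituted, electron‑poor butenolide alkene is inert to OsO4, and gives the C1 aldehyde.

Step 4
Reactants: 8 4‑[4‑{[(tert‑butyldimethylsilyl)oxy]methyl}‑5‑oxo‑2,5‑dihydrofuran‑3‑yl]butanal
Product: 9 2‑methylidene‑4‑[4‑{[(tert‑butyldimethylsilyl)oxy]methyl}‑5‑oxo‑2,5‑dihydrofuran‑3‑yl]butanal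
Conditions: 37% aq. HCHO, pyrrolidine (10 mol%), EtCO2H (10 mol%), i‑PrOH, 45 °C
Reagents that add atoms: formaldehyde C=O
Why: Amine‑catalysed α‑methylenation of an aldehyde (Mannich condensation with formaldehyde, then loss of the amine) installs the C10=C14 methylene at the only enolisable aldehyde α‑carbon under nearly neutral conditions that should leave the butenolide and silyl ether untouched.

Step 5
Reactants: 10 but‑3‑yn‑2‑ol (racemic)
Product: 12 (Z)‑4‑iodo‑3‑methylbut‑3‑en‑2‑ol, via alkenylmagnesium chelate 11 (not isolated)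
Conditions: MeMgBr (3 equiv), CuI (10 mol%), THF–Et2O, −10 °C to rt; I2, −78 to 0 °C; aq. NH4Cl
Reagents that add atoms: methylmagnesium bromide C[Mg]Br; iodine II
Why: Copper‑catalysed anti‑carbomagnesiation of the propargylic alkoxide (Duboudin reaction) adds methyl to the internal and magnesium to the terminal alkyne carbon, cis to the carbinol, and iodinolysis with retention should give the Z‑vinyl iodide, which fixes the C4=C5 geometry.

Step 6
Reactants: 12 (Z)‑4‑iodo‑3‑methylbut‑3‑en‑2‑ol
Product: 13 (Z)‑4‑iodo‑3‑methylbut‑3‑en‑2‑one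
Conditions: Dess–Martin periodinane, NaHCO3, CH2Cl2, 0 °C, dark
Reagents that add atoms: none
Why: Buffered Dess–Martin oxidation of the secondary allylic alcohol is non‑acidic and, run in the dark, should preserve the Z geometry of the β‑iodo enone, which is used at once.

Step 7
Reactants: 13 (Z)‑4‑iodo‑3‑methylbut‑3‑en‑2‑one; 9 2‑methylidene‑4‑[4‑{[(tert‑butyldimethylsilyl)oxy]methyl}‑5‑oxo‑2,5‑dihydrofuran‑3‑yl]butanal
Product: 15 3‑{[(tert‑butyldimethylsilyl)oxy]methyl}‑4‑[(Z)‑4‑hydroxy‑8‑iodo‑7‑methyl‑3‑methylidene‑6‑oxooct‑7‑en‑1‑yl]furan‑2(5H)‑one (free C1–OH; racemic at C1), via lithium dienolate 14 (not isolated)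
Conditions: LiHMDS, THF, −78 °C; then 9, −78 °C; AcOH quench at −78 °C
Reagents that add atoms: none
Why: Directed crossed aldol addition forms C1–C2: the ketone can be enolised only at its methyl group (C2), and the lithium enolate should add 1,2 to the non‑enolisable enal at −78 °C faster than it exchanges protons with the butenolide; the new C1 carbinol centre is formed without control, which is harmless because C1 becomes the ketone in step 14.

Step 8
Reactants: 15 aldol adduct with free C1–OH
Product: 16 4‑[(Z)‑4‑[(tert‑butyldimethylsilyl)oxy]‑8‑iodo‑7‑methyl‑3‑methylidene‑6‑oxooct‑7‑en‑1‑yl]‑3‑{[(tert‑butyldimethylsilyl)oxy]methyl}furan‑2(5H)‑one (C1–OTBS; C3 ketone)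
Conditions: TBSOTf, 2,6‑lutidine, CH2Cl2, −78 °C
Reagents that add atoms: tert‑butyldimethylsilyl triflate CC(C)(C)[Si](C)(C)OS(=O)(=O)C(F)(F)F
Why: Silyl triflate/lutidine silylation of the secondary β‑hydroxy ketone at low temperature protects O1 without retro‑aldol or β‑elimination.

Step 9
Reactants: 16 C1‑silylated C3 ketone
Product: 17 4‑[(6S,7Z)‑4‑[(tert‑butyldimethylsilyl)oxy]‑6‑hydroxy‑8‑iodo‑7‑methyl‑3‑methylideneoct‑7‑en‑1‑yl]‑3‑{[(tert‑butyldimethylsilyl)oxy]methyl}furan‑2(5H)‑one (3S alcohol; C1 epimers)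
Conditions: (R)‑Me‑CBS (1 equiv), catecholborane, toluene, −78 °C; MeOH, then aq. work‑up
Reagents that add atoms: none
Why: Corey–Bakshi–Shibata reduction: the α‑methyl‑β‑iodovinyl group acts as the large substituent and the CH2 chain as the small one, so the (R)‑oxazaborolidine should deliver hydride to the face that gives the 3S alcohol under reagent control for both C1 epimers, and catecholborane at −78 °C should not touch the butenolide, the vinyl iodide or the 1,1‑disubstituted alkene.

Step 10
Reactants: 17 3S alcohol (C1 epimers)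
Product: 18 (2S,3Z)‑6‑[(tert‑butyldimethylsilyl)oxy]‑8‑[4‑{[(tert‑butyldimethylsilyl)oxy]methyl}‑5‑oxo‑2,5‑dihydrofuran‑3‑yl]‑4‑iodo‑3‑methyl‑7‑methylideneocta‑3‑en‑2‑yl acetate, i.e. the γ‑unsubstituted butenolide with tethered Z‑vinyl iodide, C3–OAc (S), C1–OTBS (epimers), C13–OTBS
Conditions: Ac2O, pyridine, DMAP (cat.), CH2Cl2, 0 °C to rt
Reagents that add atoms: acetic anhydride CC(=O)OC(C)=O
Why: DMAP‑catalysed acetylation of the secondary allylic alcohol installs the C3 acetate of the target with retention of configuration.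

Step 11
Reactants: 18 butenolide with tethered Z‑vinyl iodide
Product: 20 (3S,6R,4Z)‑3‑acetoxy‑1,13‑bis[(tert‑butyldimethylsilyl)oxy]germacra‑4,7(11),10(14)‑trien‑12,6‑olide (C1 epimers), via trimethylsilyloxyfuran 19 (not isolated)
Conditions: TMSOTf, Et3N, CH2Cl2, 0 °C; evaporation, pentane filtration; then Pd2(dba)3 (10 mol%), DTBM‑SEGPHOS (22 mol%) of the handedness required for 6R, ZnF2 (0.6 equiv), toluene–DMF 9:1, 50 °C, slow addition to 2 mM
Reagents that add atoms: none
Why: Proposed new method: the butenolide is O‑silylated to its 2‑silyloxyfuran 19 (a neutral, latent dienolate), Pd(0) inserts into the C5–I bond with retention of the Z geometry, fluoride from ZnF2 moves the furanolate from silicon to zinc and then to palladium, and C(sp2)–C(sp3) reductive elimination at the γ‑carbon forms C5–C6. The closest known reactions are Pd‑catalysed γ‑arylation of butenolide dienolates and of silyl dienolates, Pd/ZnF2 arylation of silyl ketene acetals, and intramolecular Pd‑catalysed alkenylation of enolates with vinyl halides to five‑ and six‑membered rings; a macrocyclising, face‑selective γ‑alkenylation has not been shown. The ten‑membered carbocycle closes by reductive elimination from an eleven‑membered palladacycle (C5–Pd–C6), favoured over oligomerisation by slow addition at 2 mM. C6 is created from the planar furanolate, and its 6R configuration has to be imposed by the C2‑symmetric bisphosphine on palladium in its matched pairing with the allylic C3 acetate centre (both ligand antipodes are to be compared). γ‑ over α‑coupling is secured by the fully substituted C11 and by restoration of the conjugated butenolide; coupling over 6‑exo Heck insertion into C10=C14 and over ionisation of the C3 acetate relies on the chelating ligand, retained iodide, low polarity and 50 °C, which leave no free site for alkene insertion. Silyl transfer is used in place of a Brønsted base because the product is more acidic at C6 than 18, so that in the absence of base C6 should not epimerise and C4=C5 should not move into conjugation.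

Step 12
Reactants: 20 macrocyclic bis‑silyl ether (C1 epimers)
Product: 21 (3S,6R,4Z)‑3‑acetoxy‑1,13‑dihydroxygermacra‑4,7(11),10(14)‑trien‑12,6‑olide (C1 epimers)
Conditions: HF·pyridine, pyridine, THF, 0 °C to rt
Reagents that add atoms: none
Why: Fluoride‑mediated cleavage of both silyl ethers under buffered acidic conditions should leave the acetate, the lactone and the C3 and C6 centres untouched and avoids base‑induced acetyl migration.

Step 13
Reactants: 21 diol (C1 epimers)
Product: 22 (3S,6R,4Z)‑3,13‑diacetoxy‑1‑hydroxygermacra‑4,7(11),10(14)‑trien‑12,6‑olide (C1 epimers)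
Conditions: AcCl (1.1 equiv), 2,4,6‑collidine, CH2Cl2, −78 °C
Reagents that add atoms: acetyl chloride CC(=O)Cl
Why: Kinetically selective acylation of the unhindered primary allylic alcohol over the secondary C1 alcohol with one equivalent of acid chloride and a hindered pyridine base at low temperature.

Step 14
Reactants: 22 C13 acetate with free C1–OH (C1 epimers)
Product: 23 (3S,6R,4Z)‑3,13‑diacetoxy‑1‑oxogermacra‑4,7(11),10(14)‑trien‑12,6‑olide (target, CNP0272505.1)
Conditions: Dess–Martin periodinane, NaHCO3, CH2Cl2, 0 °C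
Reagents that add atoms: none
Why: Dess–Martin oxidation of the secondary allylic alcohol under buffered, non‑basic conditions should give the α‑methylene ketone without β‑elimination of the C3 acetate and removes the C1 stereocentre, so both C1 epimers converge on the target.

**Compound list**

1 | but‑2‑yne‑1,4‑diol | OCC#CCO | starting material
2 | 5‑bromopent‑1‑ene | C=CCCCBr | starting material
3 | pent‑4‑en‑1‑ylmagnesium bromide | C=CCCC[Mg]Br | intermediate (not isolated)
4 | alkenylmagnesium chelate from 1 and 3 (C–Mg trans to pentenyl) | C=CCCC/C(CO[Mg]Br)=C(/[Mg]Br)CO[Mg]Br | intermediate (not isolated)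
5 | (Z)‑2,3‑bis(hydroxymethyl)octa‑2,7‑dienoic acid | C=CCCC/C(CO)=C(/C(=O)O)CO | intermediate (not isolated)
6 | 3‑(hydroxymethyl)‑4‑(pent‑4‑en‑1‑yl)furan‑2(5H)‑one | O=C1OCC(CCCC=C)=C1CO | intermediate
7 | 3‑{[(tert‑butyldimethylsilyl)oxy]methyl}‑4‑(pent‑4‑en‑1‑yl)furan‑2(5H)‑one | O=C1OCC(CCCC=C)=C1CO[Si](C)(C)C(C)(C)C | intermediate
8 | 4‑[4‑{[(tert‑butyldimethylsilyl)oxy]methyl}‑5‑oxo‑2,5‑dihydrofuran‑3‑yl]butanal | O=C1OCC(CCCC=O)=C1CO[Si](C)(C)C(C)(C)C | intermediate
9 | 2‑methylidene‑4‑[4‑{[(tert‑butyldimethylsilyl)oxy]methyl}‑5‑oxo‑2,5‑dihydrofuran‑3‑yl]butanal | O=C1OCC(CCC(=C)C=O)=C1CO[Si](C)(C)C(C)(C)C | intermediate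
10 | but‑3‑yn‑2‑ol (racemic) | CC(O)C#C | starting material
11 | alkenylmagnesium chelate from 10 (C–Mg cis to the carbinol) | CC(O[Mg]Br)/C(C)=C\[Mg]Br | intermediate (not isolated)
12 | (Z)‑4‑iodo‑3‑methylbut‑3‑en‑2‑ol | CC(O)/C(C)=C\I | intermediate
13 | (Z)‑4‑iodo‑3‑methylbut‑3‑en‑2‑one | CC(=O)/C(C)=C\I | intermediate
14 | lithium dienolate of 13 | [Li]OC(=C)/C(C)=C\I | intermediate (not isolated)
15 | aldol adduct, C1–OH free, C3 ketone (racemic at C1) | O=C1OCC(CCC(=C)C(O)CC(=O)/C(C)=C\I)=C1CO[Si](C)(C)C(C)(C)C | intermediate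
16 | C1‑O‑TBS ether of 15 | O=C1OCC(CCC(=C)C(O[Si](C)(C)C(C)(C)C)CC(=O)/C(C)=C\I)=C1CO[Si](C)(C)C(C)(C)C | intermediate
17 | 3S alcohol (C1 epimers) | O=C1OCC(CCC(=C)C(O[Si](C)(C)C(C)(C)C)C[C@H](O)/C(C)=C\I)=C1CO[Si](C)(C)C(C)(C)C | intermediate
18 | 3S acetate, γ‑unsubstituted butenolide with tethered Z‑vinyl iodide (C1 epimers) | O=C1OCC(CCC(=C)C(O[Si](C)(C)C(C)(C)C)C[C@H](OC(C)=O)/C(C)=C\I)=C1CO[Si](C)(C)C(C)(C)C | intermediate
19 | 2‑(trimethylsilyloxy)furan derived from 18 | C[Si](C)(C)Oc1occ(CCC(=C)C(O[Si](C)(C)C(C)(C)C)C[C@H](OC(C)=O)/C(C)=C\I)c1CO[Si](C)(C)C(C)(C)C | intermediate (not isolated)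
20 | (3S,6R,4Z)‑3‑acetoxy‑1,13‑bis[(tert‑butyldimethylsilyl)oxy]germacra‑4,7(11),10(14)‑trien‑12,6‑olide (C1 epimers) | C=C1CCC2=C(CO[Si](C)(C)C(C)(C)C)C(=O)O[C@@H]2/C=C(/C)[C@@H](OC(C)=O)CC1O[Si](C)(C)C(C)(C)C | intermediate
21 | (3S,6R,4Z)‑3‑acetoxy‑1,13‑dihydroxygermacra‑4,7(11),10(14)‑trien‑12,6‑olide (C1 epimers) | C=C1CCC2=C(CO)C(=O)O[C@@H]2/C=C(/C)[C@@H](OC(C)=O)CC1O | intermediate
22 | (3S,6R,4Z)‑3,13‑diacetoxy‑1‑hydroxygermacra‑4,7(11),10(14)‑trien‑12,6‑olide (C1 epimers) | C=C1CCC2=C(COC(C)=O)C(=O)O[C@@H]2/C=C(/C)[C@@H](OC(C)=O)CC1O | intermediate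
23 | (3S,6R,4Z)‑3,13‑diacetoxy‑1‑oxogermacra‑4,7(11),10(14)‑trien‑12,6‑olide | C=C1CCC2=C(COC(C)=O)C(=O)O[C@@H]2/C=C(/C)[C@@H](OC(C)=O)CC1=O | target

**Step count**

Total step count: 14. Longest linear sequence: 12 steps (steps 1–4 and 7–14, from but‑2‑yne‑1,4‑diol).

**Steps most likely to fail**

1. Step 11 (Proposed new method).
 - What may go wrong: transmetalation and reductive elimination through the eleven‑membered palladacycle may be slower than 6‑exo Heck insertion of the alkenylpalladium into the C10=C14 methylene, than ionisation of the allylic C3 acetate, or than intermolecular coupling. The face selectivity at C6 may also be low.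
 - Fallback (known chemistry, same C5–C6 bond): it sets out from 18. Silyloxyfuran 19 is made as in step 11 and oxidised at C6 with dimethyldioxirane (acetone, −78 °C) to the γ‑hydroxybutenolide F1. Trimethylsilyldiazomethane (MeOH–toluene, 0 °C) opens this pseudo‑acid to the methyl (Z)‑formyl ester F2, which carries C6 as an aldehyde. An intramolecular Nozaki–Hiyama–Kishi reaction (CrCl2, cat. NiCl2, DMSO–THF, rt, 2 mM) adds the C5 alkenylchromium to the C6 aldehyde, and the Z‑γ‑alkoxy ester lactonises. The C6 epimers would be separated, or the face biased with a chiral sulfonamide ligand on chromium. The sequence comes back to the route at 20.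

2. Step 7.
 - What may go wrong: proton transfer from the acidic C6 methylene of the butenolide to the lithium dienolate, conjugate addition or polymerisation of the 2‑alkylacrolein, or Z to E isomerisation of the β‑iodo enone during enolisation.
 - Fallback: it sets out from 13. TMSOTf/Et3N (CH2Cl2, 0 °C) gives the silyl dienol ether F3, which is added to 9 in a Lewis‑acid‑mediated Mukaiyama aldol reaction (BF3·OEt2, CH2Cl2, −78 °C; mild aqueous work‑up), so that no basic enolate meets the butenolide. It comes back to the route at 15.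

3. Step 9.
 - What may go wrong: poor facial selectivity in the ketone reduction (epimeric C1 silyl ether nearby, twisted Z‑iodo enone), or competing conjugate reduction with loss of the vinyl iodide.
 - Fallback: C3 is set in the C–C bond formation with reversed polarity. It sets out from 9: MeMgBr (THF, −78 °C) gives the allylic alcohol F4, and Dess–Martin oxidation gives the methyl enone F5. Separately, commercial propargyl alcohol is converted by MeMgBr/CuI then I2 into (Z)‑3‑iodo‑2‑methylprop‑2‑en‑1‑ol F6 and oxidised with MnO2 to (Z)‑3‑iodo‑2‑methylacrylaldehyde F7. A Paterson boron aldol reaction of F5 (Ipc2BCl, Et3N; the Ipc antipode that gives 3S) with F7 gives the 3S β‑hydroxy ketone F8. Acetylation (Ac2O, pyridine, 0 °C) gives the acetate F9, Luche reduction (NaBH4, CeCl3, MeOH, −40 °C) gives the C1 alcohol F10, and silylation (TBSOTf, 2,6‑lutidine) brings the sequence back to the route at 18.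

Further compounds
F1 | step 11 | γ‑hydroxybutenolide (C6–OH, epimers) derived from 18 | O=C1OC(O)C(CCC(=C)C(O[Si](C)(C)C(C)(C)C)C[C@H](OC(C)=O)/C(C)=C\I)=C1CO[Si](C)(C)C(C)(C)C
F2 | step 11 | methyl (Z)‑formyl ester (ring‑opened, C6 aldehyde) | COC(=O)/C(CO[Si](C)(C)C(C)(C)C)=C(\C=O)CCC(=C)C(O[Si](C)(C)C(C)(C)C)C[C@H](OC(C)=O)/C(C)=C\I
F3 | step 7 | (Z)‑(4‑iodo‑3‑methylbuta‑1,3‑dien‑2‑yloxy)trimethylsilane | C=C(O[Si](C)(C)C)/C(C)=C\I
F4 | step 9 | allylic alcohol from 9 and MeMgBr | O=C1OCC(CCC(=C)C(C)O)=C1CO[Si](C)(C)C(C)(C)C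
F5 | step 9 | methyl enone (C1 ketone, C2 methyl) | O=C1OCC(CCC(=C)C(C)=O)=C1CO[Si](C)(C)C(C)(C)C
F6 | step 9 | (Z)‑3‑iodo‑2‑methylprop‑2‑en‑1‑ol | OC/C(C)=C\I
F7 | step 9 | (Z)‑3‑iodo‑2‑methylacrylaldehyde | O=C/C(C)=C\I
F8 | step 9 | 3S β‑hydroxy ketone (C1 ketone) | O=C1OCC(CCC(=C)C(=O)C[C@H](O)/C(C)=C\I)=C1CO[Si](C)(C)C(C)(C)C
F9 | step 9 | 3S β‑acetoxy ketone (C1 ketone) | O=C1OCC(CCC(=C)C(=O)C[C@H](OC(C)=O)/C(C)=C\I)=C1CO[Si](C)(C)C(C)(C)C
F10 | step 9 | 3S acetate with free C1–OH (C1 epimers) | O=C1OCC(CCC(=C)C(O)C[C@H](OC(C)=O)/C(C)=C\I)=C1CO[Si](C)(C)C(C)(C)C
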